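**Plan**

1. Retrosynthetic cuts, in order: C15–C5′ (vinylogous aldol of an intact 4-methylfuranone ring), C13=C14 (olefination of a C13 methyl ketone), the C18–O bond (C–H oxidation directed by 6α-OH), then the C6–C7 and C8–O bonds of ring B together.
2. Enabling feature: ring B carries the 1,3-diol C6(OH)–C7H2–C8(OH)(CH3) next to the ring fusion, which is the retron of an aldehyde–alkene (Prins) cyclisation ended by water; the precursor is a ring A aldehyde (CHO on C5) whose neighbour C10 carries C9 with a 2-propenyl group.
3. Forward: ring A comes from β-cyclocitral; an enantioselective ester-enolate Claisen rearrangement joins C9 to C10; a temporary δ-lactone (C6–O–C8) leads to the aldehyde/2-propenyl stage; ring B closes last; the heterocycles used afterwards (cyclic ketal, oxasilinane) are temporary and are opened again; the butenolide ring is brought in intact.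
4. Stereochemistry: C9 and C10 from the chair of the Claisen step under reagent control; C5 from hydroboration anti to the axial methyl groups; C6 and C8 from the chair of the ring closure; C4 from selective oxidation of the equatorial methyl group next to 6α-OH; C13=C14 from the olefination; C15 and C5′ from a catalyst-controlled vinylogous aldol reaction.

Key step: step 10

Numbering: labdane-type numbers are used throughout (ring A C1–C5 and C10; ring B C5–C10; C17 on C8; C18 (α) and C19 (β) on C4; C20 on C10; side chain C11–C16; butenolide C1′–C5′), with α below and β above the plane of the usual drawing.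

Assumption: the absolute sense of induction of the chiral boron reagent (step 4) and of the titanium–BINOL catalyst (step 17) is taken by analogy with simpler substrates; if the opposite sense is found, the other enantiomer of the controller is used.

**Route**

Step 1
Reactants: 1 β-cyclocitral
Product: 2 β-cyclogeraniol
Conditions: NaBH4, MeOH, 0 °C
Reagents that add atoms: none
Why: 1,2-reduction of the hindered enal by borohydride should give the primary allylic alcohol needed for the Claisen step, and no stereocentre is formed.

Step 2
Reactants: 3 5-oxohexanoic acid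
Product: 4 4-(2-methyl-1,3-dithian-2-yl)butanoic acid
Conditions: HS(CH2)3SH, BF3·OEt2, CH2Cl2, 0 °C → rt
Reagents that add atoms: propane-1,3-dithiol, SCCCS
Why: Lewis acid thioketalisation masks the future C13 ketone in a form that should survive the boron enolate, borane, MeLi and ylide chemistry that follows and that is removed oxidatively in step 9.

Step 3
Reactants: 2 β-cyclogeraniol; 4 4-(2-methyl-1,3-dithian-2-yl)butanoic acid
Product: 5 β-cyclogeranyl 4-(2-methyl-1,3-dithian-2-yl)butanoate
Conditions: DCC, DMAP, CH2Cl2, rt
Reagents that add atoms: none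
Why: Steglich esterification of the primary allylic alcohol places the future C8–C13 chain on the oxygen of C6 and so assembles the allyl ester for the sigmatropic step.

Step 4
Reactants: 5 β-cyclogeranyl 4-(2-methyl-1,3-dithian-2-yl)butanoate
Product: 6 Claisen acid (9α-H; 10β-CH3; exocyclic C5=C6)
Conditions: (R,R)-2-bromo-4,5-diphenyl-1,3-bis[3,5-bis(trifluoromethyl)phenylsulfonyl]-1,3,2-diazaborolidine, i-Pr2NEt, CH2Cl2, −78 °C → rt; then H2O
Reagents that add atoms: none
Why: Enantioselective Ireland–Claisen rearrangement through a chiral O-boron ketene acetal, in which the (Z)-O-boron enolate (chain cis to O–B) should rearrange through a chair that has the ring methyl group (cis to the CH2O carbon across the ring double bond) axial, so that the C9–C10 bond forms with H9 anti to the C10 methyl group as in the target (the chair is a template of ring B), while the twofold-symmetric sulfonamide ligand on boron chooses the face of the tetrasubstituted alkene and with it the absolute configuration of the quaternary C10 and of C9.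

Step 5
Reactants: 6 Claisen acid
Product: 7 methyl ester of 6
Conditions: Me3SiCHN2, MeOH/PhMe, 0 °C
Reagents that add atoms: (trimethylsilyl)diazomethane, C[Si](C)(C)C=[N+]=[N-]
Why: Neutral O-methylation of the acid with the diazomethane surrogate avoids base at the epimerisable C9 and alkylation at sulfur, and gives an ester that borane reduces only slowly.

Step 6
Reactants: 7 methyl ester of 6
Product: 9 trans-fused δ-lactone (C6–O–C8; 5α-H), via hydroxy ester 8 (not isolated)
Conditions: BH3·THF, THF, 0 °C → rt; Me3NO·2H2O, 65 °C; then PPTS, PhMe, 80 °C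
Reagents that add atoms: trimethylamine N-oxide, C[N+](C)(C)[O-]
Why: Anti-Markovnikov hydroboration–oxidation of the exocyclic methylene followed by acid-catalysed lactonisation, in which borane should add to the face opposite the axial methyl groups on C4 and C10 (the branched C9 substituent being equatorial) and so place the new hydrogen on the α face of C5 with C6 trans to C9, the amine oxide oxidises the C–B bond without touching the dithiane, and the primary alcohol closes the six-membered lactone onto the C8 ester.

Step 7
Reactants: 9 trans-fused δ-lactone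
Product: 10 δ-hydroxy methyl ketone (ring-chain tautomer of the methyl lactol)
Conditions: MeLi, THF, −78 °C; then H2O
Reagents that add atoms: methyllithium, [Li]C
Why: Single addition of MeLi to the lactone should stop at the lithium hemiketal at low temperature, so that after work-up C8 carries the methyl group that becomes C17 and the C6 oxygen is freed as the primary alcohol, with no stereocentre of the target formed or touched.

Step 8
Reactants: 10 δ-hydroxy methyl ketone
Product: 11 2-propenyl alcohol
Conditions: Ph3PCH3Br, KOtBu, THF, 0 → 50 °C
Reagents that add atoms: methyltriphenylphosphonium bromide, C[P+](c1ccccc1)(c1ccccc1)c1ccccc1.[Br-]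
Why: Wittig methylenation of the open-chain ketone tautomer converts the C8 carbonyl into the 2-propenyl group (C7=C8 with C17) that is the π-nucleophile of the key step, and the hindered tertiary C9–H is slow to enolise so that C9 should keep its configuration.

Step 9
Reactants: 11 2-propenyl alcohol
Product: 12 keto aldehyde
Conditions: Dess–Martin periodinane, wet MeCN/CH2Cl2, rt
Reagents that add atoms: water, O
Why: Dess–Martin oxidation of the primary alcohol to the C6 aldehyde, with the same reagent in wet solvent also removing the dithiane oxidatively to unmask the C13 ketone (a known second use of this reagent), in a medium mild enough to leave C5 and C9 unchanged.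

Step 10
Reactants: 12 keto aldehyde
Product: 13 keto diol (6α-OH; 8α-OH; equilibrates with its 8-O–C13 hemiketal)
Conditions: 0.5 M aq. H2SO4, THF, 0 °C → rt
Reagents that add atoms: water, O
Why: Protonation of the hindered C6 aldehyde gives an electrophile that is attacked by the terminal carbon C7 of the 2-propenyl group on C9, so that the C6–C7 bond and ring B (C5, C6, C7, C8, C9, C10) form through a chair transition state and leave a tertiary cation at C8, which is captured by water, either directly or through the side-chain carbonyl oxygen followed by hydrolysis of the resulting oxocarbenium ion. The closest known reaction types are the acid-mediated cyclisation of citronellal to p-menthane-3,8-diol and the type 2 carbonyl–ene/Prins cyclisations of 6-methylhept-6-enals to 3-substituted cyclohexanols, and the C8 cation with its capture from the α face copies the water-terminated cyclisation presumed to form 8-hydroxylabdanes in nature. Ring B closes in a 6-endo mode with respect to the alkene (both alkene carbons end in the ring) and exo with respect to the carbonyl group. C6 is set by the chair, in which the carbonyl oxygen takes the equatorial (α) position because the axial position is blocked by the axial methyl groups on C4 and C10; C8 is set by attack of the oxygen nucleophile on the face opposite the axial C10 methyl group, which leaves the C8 methyl group axial (β) and the hydroxyl equatorial (α); C5 and C9 keep the trans arrangement from steps 4 and 6, which gives the trans ring fusion. The step needs the aldehyde to react in preference to the methyl ketone and hydration to win over proton loss: the aldehyde and the alkene sit on adjacent ring carbons and are held close, and a water-rich medium at low temperature should favour kinetic hydration and keep the new tertiary alcohol from ionising again.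

Step 11
Reactants: 13 keto diol
Product: 14 cyclic methyl ketal (8α,13-epoxy-13-methoxy; 6α-OH free)
Conditions: MeOH, PPTS, rt
Reagents that add atoms: methanol, CO
Why: Acid-catalysed ketalisation of the δ-hydroxy ketone through its hemiketal gives a temporary six-membered mixed ketal that masks both the C13 ketone and the tertiary 8α-OH, leaving 6α-OH as the only free hydroxyl, and the ketal carbon is an anomeric mixture of no consequence.

Step 12
Reactants: 14 cyclic methyl ketal
Product: 18 keto triol (6α,8α,18-triol), via hydridosilyl ether 15 (not isolated), via oxasilinane 16 (not isolated), via diol methyl ketal 17 (not isolated)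
Conditions: Et2SiH2, [Ir(cod)OMe]2 (cat.), THF, rt; then [Rh(coe)2Cl]2/Xantphos (cat.), norbornene, THF, 100 °C; then H2O2, KHCO3, MeOH/THF, 50 °C; then 1 M HCl, THF, rt
Reagents that add atoms: hydrogen peroxide, OO; water, O
Why: Proposed new method: the 6α-hydroxyl is converted into its diethylhydridosilyl ether, and oxidative addition of the Si–H bond to rhodium followed by cleavage of a C–H bond of the equatorial 4α-methyl group (C18) should give the six-membered oxasilinane with norbornene as hydrogen acceptor, because C18 lies in a syn-pentane (peri) relation to the equatorial C6 oxygen and is the only primary C–H within reach (C4, C8 and C10 carry no hydrogen and the axial methyl groups C17, C19 and C20 point to the other face), after which Tamao–Fleming oxidation turns the C–Si bond into the C18–O bond and makes C4 a stereocentre (CH2OH α, CH3 β) and aqueous acid opens the temporary ketal; the closest known reaction type is the hydroxyl-directed silylation of γ-methyl C–H bonds of secondary alcohols and of δ-methyl C–H bonds of tertiary alcohols with iridium or rhodium catalysts followed by oxidation to 1,3- and 1,4-diols, which has not been shown for a δ-methyl group of a hindered secondary alcohol of this kind.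

Step 13
Reactants: 18 keto triol; 19 diethyl {2-[methoxy(methyl)amino]-2-oxoethyl}phosphonate
Product: 20 (E)-N-methoxy-N-methyl enamide triol
Conditions: NaH, THF, 0 → 65 °C
Reagents that add atoms: none
Why: Horner–Wadsworth–Emmons olefination of the methyl ketone, which reacts through the open form of its hemiketal, should give mainly the (E)-trisubstituted C13=C14 alkene (the larger C12 chain trans to the carbonyl group), with any (Z) isomer removed by chromatography, and it brings in C14 and C15 at the amide oxidation level.

Step 14
Reactants: 20 (E)-N-methoxy-N-methyl enamide triol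
Product: 21 tris(triethylsilyl) ether
Conditions: Et3SiOTf, 2,6-lutidine, CH2Cl2, −78 → 0 °C
Reagents that add atoms: triethylsilyl trifluoromethanesulfonate, CC[Si](CC)(CC)OS(=O)(=O)C(F)(F)F
Why: The silyl triflate should silylate the primary, the hindered secondary and the tertiary hydroxyl alike, which keeps them out of the hydride reduction and the Lewis acid step and allows a single fluoride deprotection at the end.

Step 15
Reactants: 21 tris(triethylsilyl) ether
Product: 22 (E)-enal
Conditions: i-Bu2AlH, THF, −78 °C; then aq. potassium sodium tartrate
Reagents that add atoms: none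
Why: Reduction of the N-methoxy-N-methyl amide stops at the chelated tetrahedral aluminium adduct, which on work-up should give the α,β-unsaturated aldehyde without loss of the alkene geometry.

Step 16
Reactants: 23 4-methylfuran-2(5H)-one
Product: 24 4-methyl-2-(trimethylsilyloxy)furan
Conditions: Me3SiOTf, Et3N, CH2Cl2, 0 °C
Reagents that add atoms: trimethylsilyl trifluoromethanesulfonate, C[Si](C)(C)OS(=O)(=O)C(F)(F)F
Why: Soft enolisation and O-silylation of the butenolide gives the aromatic 2-silyloxyfuran, the γ-nucleophilic dienolate equivalent that carries the intact lactone ring into the last C–C bond formation.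

Step 17
Reactants: 22 (E)-enal; 24 4-methyl-2-(trimethylsilyloxy)furan
Product: 26 aldol adduct (15S; 5′S; tris-triethylsilyl ether), via trimethylsilyl ether 25 (not isolated)
Conditions: Ti(OiPr)4 (cat.), (R)-BINOL (cat.), Et2O, −20 °C; then citric acid, MeOH, 0 °C
Reagents that add atoms: none
Why: Catalytic enantioselective vinylogous Mukaiyama aldol reaction, in which the silyloxyfuran attacks the enal carbonyl (1,2-addition) through its γ-carbon in an open transition state that favours the threo (like) relation of C5′ and C15 while the chiral titanium BINOLate chooses the aldehyde face, so that both new centres are set by the catalyst independently of the remote decalin, and mild methanolysis removes only the trimethylsilyl group.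

Step 18
Reactants: 26 aldol adduct
Product: 27 target CNP0255788.1
Conditions: HF·pyridine, pyridine, THF, 0 °C → rt
Reagents that add atoms: none
Why: Fluoride-mediated cleavage of the three triethylsilyl ethers under buffered conditions should free the 6α-, 8α- and 18-hydroxyls without base that could epimerise or cleave the γ-(hydroxyalkyl)butenolide.

**Compound list**

1 | β-cyclocitral (2,6,6-trimethylcyclohex-1-ene-1-carbaldehyde) | CC1=C(C=O)C(C)(C)CCC1 | starting material
2 | β-cyclogeraniol ((2,6,6-trimethylcyclohex-1-en-1-yl)methanol) | CC1=C(CO)C(C)(C)CCC1 | intermediate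
3 | 5-oxohexanoic acid | CC(=O)CCCC(=O)O | starting material
4 | 4-(2-methyl-1,3-dithian-2-yl)butanoic acid | CC1(CCCC(=O)O)SCCCS1 | intermediate
5 | (2,6,6-trimethylcyclohex-1-en-1-yl)methyl 4-(2-methyl-1,3-dithian-2-yl)butanoate | CC1=C(COC(=O)CCCC2(C)SCCCS2)C(C)(C)CCC1 | intermediate
6 | (2R)-4-(2-methyl-1,3-dithian-2-yl)-2-[(1R)-1,3,3-trimethyl-2-methylidenecyclohexyl]butanoic acid (9α-H, 10β-CH3) | CC1(SCCCS1)CC[C@@H](C(=O)O)[C@@]1(C)CCCC(C)(C)C1=C | intermediate
7 | methyl ester of 6 | CC1(SCCCS1)CC[C@@H](C(=O)OC)[C@@]1(C)CCCC(C)(C)C1=C | intermediate
8 | hydroxy ester: methyl ester with CH2OH on C5 (5α-H, 9α-H, 10β-CH3) | CC1(SCCCS1)CC[C@@H](C(=O)OC)[C@@]1(C)CCCC(C)(C)[C@@H]1CO | intermediate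
9 | trans-fused δ-lactone C6H2–O–C8(=O), oxa analogue of ring B (5α-H, 9α-H, 10β-CH3, dithianylethyl chain on C9 β) | CC1(SCCCS1)CC[C@@H]1[C@@]2(C)CCCC(C)(C)[C@@H]2COC1=O | intermediate
10 | δ-hydroxy methyl ketone: acetyl (C8) on C9, CH2OH on C5 (5α-H, 9α-H, 10β-CH3); tautomer of the methyl lactol | CC1(SCCCS1)CC[C@@H](C(C)=O)[C@@]1(C)CCCC(C)(C)[C@@H]1CO | intermediate
11 | 2-propenyl alcohol: prop-1-en-2-yl on C9, CH2OH on C5 (5α-H, 9α-H, 10β-CH3), dithiane intact | CC1(SCCCS1)CC[C@@H](C(C)=C)[C@@]1(C)CCCC(C)(C)[C@@H]1CO | intermediate
12 | keto aldehyde: CHO on C5 (5α-H), prop-1-en-2-yl and 3-oxobutyl on C9 (9α-H), 10β-CH3 | CC(=O)CC[C@@H](C(C)=C)[C@@]1(C)CCCC(C)(C)[C@@H]1C=O | intermediate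
13 | keto diol: trans-decalin with 6α-OH, 8α-OH, 8β-CH3, 4,4-dimethyl, 3-oxobutyl on C9 (β) | CC(=O)CC[C@@H]1[C@@]2(C)CCCC(C)(C)[C@@H]2[C@@H](O)C[C@@]1(C)O | intermediate
14 | cyclic methyl ketal of 13 (8α,13-epoxy-13-methoxy, 6α-OH free; anomers at C13) | COC1(C)CC[C@@H]2[C@@]3(C)CCCC(C)(C)[C@@H]3[C@@H](O)C[C@@]2(C)O1 | intermediate
15 | 6α-O-diethylhydridosilyl ether of 14 | COC1(C)CC[C@@H]2[C@@]3(C)CCCC(C)(C)[C@@H]3[C@@H](O[SiH](CC)CC)C[C@@]2(C)O1 | intermediate
16 | oxasilinane: 6α-O–SiEt2–C18 bridge, C19 methyl β | COC1(C)CC[C@@H]2[C@@]3(C)CCC[C@@](C)(C[Si]4(CC)CC)[C@@H]3[C@@H](O4)C[C@@]2(C)O1 | intermediate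
17 | diol methyl ketal: 6α-OH, 18-OH (4α-CH2OH, 4β-CH3), 8α,13-epoxy-13-methoxy | COC1(C)CC[C@@H]2[C@@]3(C)CCC[C@@](C)(CO)[C@@H]3[C@@H](O)C[C@@]2(C)O1 | intermediate
18 | keto triol: 6α-OH, 8α-OH, 18-OH, 3-oxobutyl on C9 (β) | CC(=O)CC[C@@H]1[C@@]2(C)CCC[C@@](C)(CO)[C@@H]2[C@@H](O)C[C@@]1(C)O | intermediate
19 | diethyl {2-[methoxy(methyl)amino]-2-oxoethyl}phosphonate | CCOP(=O)(CC(=O)N(C)OC)OCC | starting material
20 | (13E)-N-methoxy-N-methyl enamide (C15) of the 6α,8α,18-triol | CON(C)C(=O)/C=C(\C)CC[C@@H]1[C@@]2(C)CCC[C@@](C)(CO)[C@@H]2[C@@H](O)C[C@@]1(C)O | intermediate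
21 | 6,8,18-tris(triethylsilyl) ether of 20 | CON(C)C(=O)/C=C(\C)CC[C@@H]1[C@@]2(C)CCC[C@@](C)(CO[Si](CC)(CC)CC)[C@@H]2[C@@H](O[Si](CC)(CC)CC)C[C@@]1(C)O[Si](CC)(CC)CC | intermediate
22 | (13E)-enal (C15 aldehyde), 6,8,18-tris(triethylsilyl) ether | O=C/C=C(\C)CC[C@@H]1[C@@]2(C)CCC[C@@](C)(CO[Si](CC)(CC)CC)[C@@H]2[C@@H](O[Si](CC)(CC)CC)C[C@@]1(C)O[Si](CC)(CC)CC | intermediate
23 | 4-methylfuran-2(5H)-one | CC1=CC(=O)OC1 | starting material
24 | 4-methyl-2-(trimethylsilyloxy)furan | Cc1coc(O[Si](C)(C)C)c1 | intermediate
25 | aldol adduct as 15-O-trimethylsilyl ether (15S, 5′S), 6,8,18-tris(triethylsilyl) ether | CC1=CC(=O)O[C@@H]1[C@@H](O[Si](C)(C)C)/C=C(\C)CC[C@@H]1[C@@]2(C)CCC[C@@](C)(CO[Si](CC)(CC)CC)[C@@H]2[C@@H](O[Si](CC)(CC)CC)C[C@@]1(C)O[Si](CC)(CC)CC | intermediate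
26 | aldol adduct with free 15-OH (15S, 5′S), 6,8,18-tris(triethylsilyl) ether | CC1=CC(=O)O[C@@H]1[C@@H](O)/C=C(\C)CC[C@@H]1[C@@]2(C)CCC[C@@](C)(CO[Si](CC)(CC)CC)[C@@H]2[C@@H](O[Si](CC)(CC)CC)C[C@@]1(C)O[Si](CC)(CC)CC | intermediate
27 | CNP0255788.1: (5S)-5-[(1S,2E)-5-[(1R,2R,4S,4aR,5R,8aS)-2,4-dihydroxy-5-(hydroxymethyl)-2,5,8a-trimethyldecahydronaphthalen-1-yl]-1-hydroxy-3-methylpent-2-en-1-yl]-4-methylfuran-2(5H)-one | CC1=CC(=O)O[C@@H]1[C@@H](O)/C=C(\C)CC[C@@H]1[C@@]2(C)CCC[C@@](C)(CO)[C@@H]2[C@@H](O)C[C@@]1(C)O | target

**Step count and risks**

Total step count: 18. Longest linear sequence: 16 steps (steps 1, 3 to 15, 17 and 18, from β-cyclocitral).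

Steps most likely to fail:

1. Step 12 (proposed new method). The catalyst may fail to cleave the hindered neopentyl-type C–H bond, or the hydridosilyl ether may be lost by redistribution or react elsewhere before C–H cleavage. The fallback uses known photochemistry and sets out from 14. NOCl/pyridine should give the 6α-nitrite ester F1. Irradiation (Barton nitrite photolysis) should move a hydrogen from C18 to the C6 alkoxy radical through a six-membered transition state and, after recombination with NO and tautomerisation, give the 18-oxime F2. Exchange of the oxime with aqueous NaHSO3 should give the 18-aldehyde F3 (present as its 6,18-lactol), and NaBH4 should reduce it to the diol methyl ketal 17, which is hydrolysed to 18 as in the last stage of step 12.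

2. Step 10 (key step). The C8 cation may lose a proton to give alkenes, the tertiary alcohol may re-ionise and be captured from the other face, or the methyl ketone may compete as electrophile.

3. Step 4. The rearrangement at the tetrasubstituted alkene may be slow, with loss of facial control by the boron ligand or passage through a boat transition state that erodes the C9/C10 relation. The fallback sets out from 5. A plain Ireland–Claisen rearrangement (KN(SiMe3)2, Me3SiCl, PhMe, −78 → 80 °C) should pass through the (Z)-silyl ketene acetal F4 and the racemic trimethylsilyl ester F5 and give, after aqueous work-up, acid 6 together with its enantiomer F6. Crystallisation of the 1-phenylethylammonium salt of 6 F7 (made with amine of the appropriate handedness) and acidification should return to 6. A C9 epimer, if formed, can be corrected at lactone 9 by kinetic protonation of its enolate from the α face.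

Further compounds
F1 | step 12 | 6α-nitrite ester of cyclic methyl ketal 14 | COC1(C)CC[C@@H]2[C@@]3(C)CCCC(C)(C)[C@@H]3[C@@H](ON=O)C[C@@]2(C)O1
F2 | step 12 | 18-oxime (4α-CH=NOH, 4β-CH3, 6α-OH) of the cyclic methyl ketal | COC1(C)CC[C@@H]2[C@@]3(C)CCC[C@@](C)(C=NO)[C@@H]3[C@@H](O)C[C@@]2(C)O1
F3 | step 12 | 18-aldehyde (4α-CHO, 6α-OH; as its 6,18-lactol) of the cyclic methyl ketal | COC1(C)CC[C@@H]2[C@@]3(C)CCC[C@@](C)(C=O)[C@@H]3[C@@H](O)C[C@@]2(C)O1
F4 | step 4 | (Z)-O-trimethylsilyl ketene acetal of ester 5 | C[Si](C)(C)O/C(OCC1=C(C)CCCC1(C)C)=C\CCC1(C)SCCCS1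
F5 | step 4 | trimethylsilyl ester of acid 6 (racemic) | CC1(SCCCS1)CC[C@@H](C(=O)O[Si](C)(C)C)[C@@]1(C)CCCC(C)(C)C1=C
F6 | step 4 | enantiomer of acid 6 | CC1(SCCCS1)CC[C@H](C(=O)O)[C@]1(C)CCCC(C)(C)C1=C
F7 | step 4 | 1-phenylethylammonium salt of acid 6 (one enantiomer of the amine, drawn without its configuration) | CC1(SCCCS1)CC[C@@H](C(=O)[O-])[C@@]1(C)CCCC(C)(C)C1=C.CC([NH3+])c1ccccc1
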